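The single ring, the cyclohexenone (C1 carbonyl, C2 methoxy, C3, C4 hydroxyl, C5 chain, C6 methyl), is cut at C5–C6, C4–O and C2=C3. The feature exploited: C2, C1 and C6 form a methoxyacetone unit. C3, C4 and C5 map onto an enal whose β-position C5 is electrophilic and whose α-position C4 turns nucleophilic afterwards. In one flask an (R)-diarylprolinol silyl ether merges keto ester 3 (C6 activated by a removable allyl ester), O-benzoyl enal 6 and peroxide 7. Michael addition, α-benzoyloxylation and aldol condensation deliver the ring and the 4,5-cis pair. A C5 iodomethyl group is finally coupled with a C14 alkenyl iodide.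

Key step: step 3

Remarks
- Numbering: C1–C6 as above is kept for all ring compounds and their open-chain forerunners. The exocyclic carbon on C5 is C7.
- Target configuration: (4R,5R,6R), with O4 and C7 cis and C7 and the C6 methyl trans.
- Assumption: geranylacetone is used as the isomerically pure (E)-compound.
- The enal oxygen is carried as a benzoate for three reasons. It stands the acid stage of step 3. It leaves together with the C4 benzoate in step 5. No allylic ester is then present when nickel and manganese are used in step 9.
- Methanolysis comes after decarboxylation, because alkoxide would cleave the non-enolisable β-keto ester 11 by a retro-Claisen reaction.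
- The (R)-amine is needed: the (S)-series delivers heteroatom electrophiles to aldehyde α-carbons in the (S) sense (O > CHO > alkyl), and C4 must be (R).

Step 1
Reactants: 1 allyl propionate; 2 methyl methoxyacetate
Product: 3 allyl 4-methoxy-2-methyl-3-oxobutanoate (racemic)
Conditions: 1 (2.1 equiv), LDA (2.2 equiv), THF, −78 °C; 2 (1.0 equiv), −78 to −30 °C; 1 M HCl
Reagents that add atoms: none
Why: Crossed Claisen condensation in which the preformed lithium enolate of 1 acylates on the activated α-alkoxy ester 2 and the second equivalent of enolate deprotonates 3 to drive the reaction, the cold keeping the allyl ester enolate from rearranging and the new centre being enolisable and in need of no control.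

Step 2
Reactants: 4 allyl benzoate; 5 (E)-crotonaldehyde
Product: 6 (E)-4-oxobut-2-en-1-yl benzoate
Conditions: second-generation Hoveyda–Grubbs catalyst (2 mol %), 5 (3 equiv), CH2Cl2, 40 °C
Reagents that add atoms: none
Why: Olefin cross-metathesis of a terminal alkene with an electron-poor enal partner, which should give the conjugated (E)-enal under thermodynamic control while propene escapes.

Step 3
Reactants: 3 allyl 4-methoxy-2-methyl-3-oxobutanoate; 6 (E)-4-oxobut-2-en-1-yl benzoate; 7 dibenzoyl peroxide
Product: 11 allyl (4R,5S)-4-benzoyloxy-5-(benzoyloxymethyl)-2-methoxy-6-methyl-1-oxocyclohex-2-ene-6-carboxylate (4,5-cis; both C6 epimers; 6S drawn), via Michael adduct 8 (not isolated), via benzoyloxy aldehyde 9 (not isolated), via aldol 10 (not isolated)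
Conditions: (R)-2-[diphenyl(trimethylsilyloxy)methyl]pyrrolidine (20 mol %), PhCO2H (20 mol %), toluene, 0 °C to rt; then 7 (1.05 equiv), hydroquinone (10 mol %), 0 °C; then TsOH·H2O (0.5 equiv), 4 Å MS, 40 °C
Reagents that add atoms: none
Why: Proposed new method: the amine and 6 form an (E)-iminium ion, the enol of 3 adds through C6 to C5 to give 8, the amine converts the aldehyde of 8 into its (E)-enamine whose C4 attacks the O–O bond of 7 (substitution at oxygen, benzoate leaving) to give 9, and the added acid lets the C2 enol add to the C3 aldehyde (10) and expels water to give 11. Each event has a close relative, namely iminium–enamine cascades that pair a Michael addition with an α-heterofunctionalisation, enamine α-benzoyloxylation of simple aldehydes with benzoyl peroxide, and amine-catalysed Michael/aldol annulation of β-keto esters with enals, but the three have not been run as one sequence nor with an α-branched 4-alkoxy keto ester. The one ring closes by a 6-(enolexo)-exo-trig aldol addition that dehydration to the conjugated 2-methoxy enone makes irreversible. C5 is fixed by the CPh2(OSiMe3) group covering one face of the iminium ion and C4 by the same group covering the same face of the enamine, so both bonds arrive syn across the former (E)-alkene, which reads as O4/C7 cis (4R,5S) once C3 and C6 are ring members, while C6 forms as an epimer mixture that is erased in steps 4 and 5. The peroxide must choose the enamine of 8 over 3, 6 and the amine, which is secured by adding 7 only after 3 and 6 are consumed, and the aldol must wait for the oxygenation, which is secured because keto aldehydes of this type need added strong acid to condense. Only C2 can serve as aldol donor because C6 is quaternary, and both benzoates stand the acid.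

Step 4
Reactants: 11 allyl (4R,5S)-4-benzoyloxy-5-(benzoyloxymethyl)-2-methoxy-6-methyl-1-oxocyclohex-2-ene-6-carboxylate
Product: 12 (4R,5S)-4-benzoyloxy-5-(benzoyloxymethyl)-2-methoxy-6-methylcyclohex-2-en-1-one (C6 epimers; 6R drawn)
Conditions: Pd(OAc)2 (5 mol %), PPh3 (20 mol %), HCO2H (2 equiv), Et3N (2.5 equiv), THF, rt
Reagents that add atoms: none
Why: Palladium-catalysed deallylation–decarboxylation–protonation of an allyl β-keto ester with formate (Tsuji-type), in which the unhindered allyl ester should ionise far faster than the secondary ring benzoate on a trisubstituted electron-poor alkene, formate removes the allyl group as propene so that C6 is protonated and not allylated, and the C6 configuration is left open until step 5.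

Step 5
Reactants: 12 (4R,5S)-4-benzoyloxy-5-(benzoyloxymethyl)-2-methoxy-6-methylcyclohex-2-en-1-one
Product: 13 (4R,5S,6R)-4-hydroxy-5-(hydroxymethyl)-2-methoxy-6-methylcyclohex-2-en-1-one
Conditions: K2CO3 (0.3 equiv), MeOH, 0 °C to rt
Reagents that add atoms: none
Why: Base-catalysed transesterification (Zemplén-type methanolysis) frees both alcohols at once, and the same carbonate reversibly enolises C6 so that both epimers should drain into the more stable 5,6-trans isomer with C7 and the methyl group equatorial, C5 carrying no acidic hydrogen and C4 only the much less acidic γ-hydrogen of a donor-substituted enone.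

Step 6
Reactants: 13 (4R,5S,6R)-4-hydroxy-5-(hydroxymethyl)-2-methoxy-6-methylcyclohex-2-en-1-one
Product: 14 (4S,5R,6R)-4-hydroxy-5-(iodomethyl)-2-methoxy-6-methylcyclohex-2-en-1-one (same spatial arrangement as 13; descriptors change through the priority of iodine)
Conditions: I2 (1.1 equiv), PPh3 (1.1 equiv), imidazole (2 equiv), CH2Cl2, 0 °C
Reagents that add atoms: iodine, II
Why: Appel-type iodination in which the unhindered primary alcohol forms the alkoxyphosphonium salt and is displaced much faster than the flanked secondary C4 alcohol, so that no stereocentre is touched.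

Step 7
Reactants: 15 (E)-geranylacetone
Product: 17 (E)-6,10-dimethylundeca-5,9-dien-1-yne, via enol phosphate 16 (not isolated)
Conditions: LDA (1.05 equiv), THF, −78 °C; ClP(O)(OEt)2 (1.1 equiv), −78 °C to rt; then LDA (2.3 equiv), −78 °C to rt; H2O
Reagents that add atoms: diethyl chlorophosphate, CCOP(=O)(Cl)OCC (its atoms stay in 16 only and leave again on the way to 17)
Why: Known methyl ketone to terminal alkyne conversion by kinetic deprotonation at the methyl group, O-phosphorylation and base-induced elimination of the enol phosphate, which leaves the trisubstituted alkenes alone.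

Step 8
Reactants: 17 (E)-6,10-dimethylundeca-5,9-dien-1-yne
Product: 19 (1E,5E)-1-iodo-2,6,10-trimethylundeca-1,5,9-triene, via alkenylalane 18 (not isolated)
Conditions: Me3Al (2 equiv), Cp2ZrCl2 (0.25 equiv), CH2Cl2, 0 °C to rt; then I2 (1.3 equiv), THF, −30 to 0 °C
Reagents that add atoms: trimethylaluminium, C[Al](C)C (methyl group in 19; AlMe2 in 18 only); iodine, II
Why: Zirconium-catalysed Negishi carboalumination adds methyl and aluminium syn with aluminium on the terminal carbon, and iodinolysis with retention fixes the (E)-trisubstituted alkenyl iodide.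

Step 9
Reactants: 14 (4S,5R,6R)-4-hydroxy-5-(iodomethyl)-2-methoxy-6-methylcyclohex-2-en-1-one; 19 (1E,5E)-1-iodo-2,6,10-trimethylundeca-1,5,9-triene
Product: 20 (4R,5R,6R)-4-hydroxy-2-methoxy-6-methyl-5-[(2E,6E)-3,7,11-trimethyldodeca-2,6,10-trien-1-yl]cyclohex-2-en-1-one (target)
Conditions: 19 (1.5 equiv), NiBr2(dme) (10 mol %), 4,4'-di-tert-butyl-2,2'-bipyridine (10 mol %), Mn powder (3 equiv), NaI (0.5 equiv), DMA, rt
Reagents that add atoms: none
Why: Nickel-catalysed reductive cross-electrophile coupling of an alkenyl halide with a primary alkyl halide, in which zerovalent nickel inserts into the C(sp2)–I bond with retention of the (E)-geometry and the alkyl iodide enters as the C7 radical, the neutral room-temperature medium tolerating the free alcohol and the ketone and leaving C4, C5 and C6 untouched.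

Compound list
1 | allyl propionate | CCC(=O)OCC=C | starting material
2 | methyl methoxyacetate | COCC(=O)OC | starting material
3 | allyl 4-methoxy-2-methyl-3-oxobutanoate (racemic) | COCC(=O)C(C)C(=O)OCC=C | intermediate
4 | allyl benzoate | C=CCOC(=O)c1ccccc1 | starting material
5 | (E)-crotonaldehyde | C/C=C/C=O | starting material
6 | (E)-4-oxobut-2-en-1-yl benzoate | O=C/C=C/COC(=O)c1ccccc1 | intermediate
7 | dibenzoyl peroxide | O=C(OOC(=O)c1ccccc1)c1ccccc1 | starting material
8 | allyl 2-[(2S)-1-benzoyloxy-4-oxobutan-2-yl]-4-methoxy-2-methyl-3-oxobutanoate (Michael adduct, not isolated; C6 epimers, one drawn) | O=CC[C@H](COC(=O)c1ccccc1)[C@](C)(C(=O)OCC=C)C(=O)COC | intermediate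
9 | allyl 2-[(2S,3R)-1,3-bis(benzoyloxy)-4-oxobutan-2-yl]-4-methoxy-2-methyl-3-oxobutanoate (not isolated; C6 epimers, one drawn) | O=C[C@H](OC(=O)c1ccccc1)[C@H](COC(=O)c1ccccc1)[C@](C)(C(=O)OCC=C)C(=O)COC | intermediate
10 | allyl 4-benzoyloxy-5-(benzoyloxymethyl)-3-hydroxy-2-methoxy-6-methyl-1-oxocyclohexane-6-carboxylate (aldol, not isolated; C2 and C3 undefined) | COC1C(O)[C@H](OC(=O)c2ccccc2)[C@H](COC(=O)c2ccccc2)[C@](C)(C(=O)OCC=C)C1=O | intermediate
11 | allyl (4R,5S)-4-benzoyloxy-5-(benzoyloxymethyl)-2-methoxy-6-methyl-1-oxocyclohex-2-ene-6-carboxylate (4,5-cis; C6 epimers, 6S drawn) | COC1=C[C@H](OC(=O)c2ccccc2)[C@H](COC(=O)c2ccccc2)[C@](C)(C(=O)OCC=C)C1=O | intermediate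
12 | (4R,5S)-4-benzoyloxy-5-(benzoyloxymethyl)-2-methoxy-6-methylcyclohex-2-en-1-one (C6 epimers, 6R drawn) | COC1=C[C@H](OC(=O)c2ccccc2)[C@H](COC(=O)c2ccccc2)[C@@H](C)C1=O | intermediate
13 | (4R,5S,6R)-4-hydroxy-5-(hydroxymethyl)-2-methoxy-6-methylcyclohex-2-en-1-one | COC1=C[C@H](O)[C@H](CO)[C@@H](C)C1=O | intermediate
14 | (4S,5R,6R)-4-hydroxy-5-(iodomethyl)-2-methoxy-6-methylcyclohex-2-en-1-one | COC1=C[C@H](O)[C@H](CI)[C@@H](C)C1=O | intermediate
15 | (E)-geranylacetone | CC(=O)CC/C=C(\C)CCC=C(C)C | starting material
16 | diethyl (E)-6,10-dimethylundeca-1,5,9-trien-2-yl phosphate (not isolated) | C=C(CC/C=C(\C)CCC=C(C)C)OP(=O)(OCC)OCC | intermediate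
17 | (E)-6,10-dimethylundeca-5,9-dien-1-yne | C#CCC/C=C(\C)CCC=C(C)C | intermediate
18 | dimethyl[(1E,5E)-2,6,10-trimethylundeca-1,5,9-trien-1-yl]aluminium (not isolated) | C[Al](C)/C=C(\C)CC/C=C(\C)CCC=C(C)C | intermediate
19 | (1E,5E)-1-iodo-2,6,10-trimethylundeca-1,5,9-triene | I/C=C(\C)CC/C=C(\C)CCC=C(C)C | intermediate
20 | (4R,5R,6R)-4-hydroxy-2-methoxy-6-methyl-5-[(2E,6E)-3,7,11-trimethyldodeca-2,6,10-trien-1-yl]cyclohex-2-en-1-one | COC1=C[C@H](O)[C@H](C/C=C(\C)CC/C=C(\C)CCC=C(C)C)[C@@H](C)C1=O | target

Total step count: 9. Longest linear sequence: 6 (step 1 or 2, then steps 3, 4, 5, 6 and 9).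

Steps most likely to fail

1. Step 3.
What may go wrong:
- oxidation of the amine or of leftover keto ester by the peroxide;
- a slow and reversible Michael addition of the hindered donor;
- poor facial selectivity in the C–O bond formation if the C5 centre works against the catalyst;
- epimerisation at C4 or retro-Michael cleavage during the acid stage.

Fallback (known chemistry): the cascade is given up and, setting out from 3 and 6, replaced by three separately precedented reactions, each with its own work-up. The amine-catalysed Michael addition gives 8, which is isolated. Enamine α-benzoyloxylation of purified 8 with 7 follows. Its amine can now be chosen on its own merits (the same (R)-silyl ether or (R)-2-tritylpyrrolidine), and the peroxide never meets 3 or 6. This gives isolated 9. Acid-catalysed aldol condensation (TsOH, toluene) comes back to the route at 11. This fallback makes no compound outside the list (F0).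

2. Step 9.
What may go wrong:
- homocoupling or hydrodeiodination of either iodide;
- capture of the C7 radical by the enone of a second molecule;
- reduction of the enone by low-valent metal.

Fallback: the polarity of the ring fragment is reversed and a Negishi coupling is used.
- Setting out from 14, silylation (Et3SiCl, imidazole, CH2Cl2) gives the C4 triethylsilyl ether of the iodide F1.
- Zinc insertion (Zn dust, LiCl, THF) gives the alkylzinc iodide F2.
- PdCl2(dppf)-catalysed coupling with 19 gives the C4 triethylsilyl ether of the target F3.
- HF·pyridine in THF comes back to the route at 20.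

3. Step 4.
What may go wrong:
- competing ionisation of the ring allylic benzoate by zerovalent palladium;
- its hydrogenolysis by formate;
- allylation at C6 in place of protonation.

Fallback: the ester is removed without metal.
- Setting out from 2, Claisen condensation with commercial tert-butyl propionate (LDA, THF, −78 °C) gives tert-butyl 4-methoxy-2-methyl-3-oxobutanoate F4.
- The annulation of step 3 with 6 and 7 gives the tert-butyl ester analogue of 11 F5.
- CF3CO2H in CH2Cl2 gives the β-keto acid F6, which should lose carbon dioxide on warming in toluene and comes back to the route at 12.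
- Partial loss of the tert-butyl group in the acid stage of the annulation would lead to the same ketone.

Further compounds
F0 | step 3 | none | none
F1 | step 9 | (4S,5R,6R)-5-(iodomethyl)-2-methoxy-6-methyl-4-(triethylsilyloxy)cyclohex-2-en-1-one | COC1=C[C@H](O[Si](CC)(CC)CC)[C@H](CI)[C@@H](C)C1=O
F2 | step 9 | alkylzinc iodide from F1 (zinc on C7) | COC1=C[C@H](O[Si](CC)(CC)CC)[C@H](C[Zn]I)[C@@H](C)C1=O
F3 | step 9 | (4R,5R,6R)-2-methoxy-6-methyl-4-(triethylsilyloxy)-5-[(2E,6E)-3,7,11-trimethyldodeca-2,6,10-trien-1-yl]cyclohex-2-en-1-one | COC1=C[C@H](O[Si](CC)(CC)CC)[C@H](C/C=C(\C)CC/C=C(\C)CCC=C(C)C)[C@@H](C)C1=O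
F4 | step 4 | tert-butyl 4-methoxy-2-methyl-3-oxobutanoate (racemic) | COCC(=O)C(C)C(=O)OC(C)(C)C
F5 | step 4 | tert-butyl (4R,5S)-4-benzoyloxy-5-(benzoyloxymethyl)-2-methoxy-6-methyl-1-oxocyclohex-2-ene-6-carboxylate (C6 epimers, one drawn) | COC1=C[C@H](OC(=O)c2ccccc2)[C@H](COC(=O)c2ccccc2)[C@](C)(C(=O)OC(C)(C)C)C1=O
F6 | step 4 | (4R,5S)-4-benzoyloxy-5-(benzoyloxymethyl)-2-methoxy-6-methyl-1-oxocyclohex-2-ene-6-carboxylic acid (C6 epimers, one drawn) | COC1=C[C@H](OC(=O)c2ccccc2)[C@H](COC(=O)c2ccccc2)[C@](C)(C(=O)O)C1=O
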